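**Strategy.** Each 5,7-dimethoxycoumarin is cut at C4–C4a, which turns it into an aryl propiolate. This is possible because, in coumarin A (on the styryl arm) and coumarin B (on the ring CH), C3 and C4 bear only hydrogen and C4a is the one unsubstituted carbon next to the O1-bearing C8a, ortho to the C5 and para to the C7 methoxy group. A single gold-catalysed double hydroarylation therefore closes both pyran-2-one rings of bis-propiolate 29, a Z-styryl cyclohexene with both stereocentres set and each arene present as a 2-substituted 3,5-dimethoxyphenyl propiolate. The core is assembled by iridium/amine allylation, ring-closing metathesis and anti-selective enolate methylation.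

Key step: step 15

Assumption: the iridium complex of the (S)-configured phosphoramidite–olefin ligand is taken to give the (3R) benzylic centre of 11; if a first run shows the opposite sense, the (R)-ligand is used and nothing else changes.

Remark on the structure: in the target the coumarin on the ring CH and the Z-styryl arm on the quaternary carbon are cis on the cyclohexene, and both centres are R. Ring A is the arene on the styryl arm and ring B the arene on the ring CH. The descriptor of the quaternary carbon changes between S and R along the route only because the CIP priorities change.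

Step 1
Reactants: 1 2-hydroxy-4,6-dimethoxybenzaldehyde; 2 chloromethyl methyl ether
Product: 3 2-(methoxymethoxy)-4,6-dimethoxybenzaldehyde
Conditions: MOMCl, i-Pr2NEt, CH2Cl2, 0 → 23 °C
Reagents that add atoms: chloromethyl methyl ether, COCCl
Why: Base-mediated O-alkylation of the phenol (Williamson-type acetal formation) caps the oxygen that becomes O1 of coumarin B with a group that survives organometallic, basic and metathesis conditions.

Step 2
Reactants: 3 2-(methoxymethoxy)-4,6-dimethoxybenzaldehyde; 4 vinylmagnesium bromide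
Product: 5 rac-1-[2-(methoxymethoxy)-4,6-dimethoxyphenyl]prop-2-en-1-ol
Conditions: CH2=CHMgBr, THF, −78 → 0 °C; then pH 7 aqueous buffer
Reagents that add atoms: vinylmagnesium bromide, C=C[Mg]Br
Why: Grignard 1,2-addition to the aryl aldehyde gives the branched carbinol, whose configuration is irrelevant because step 5 is enantioconvergent.

Step 3
Reactants: 6 methyl 5-oxohexanoate; 7 methyltriphenylphosphonium bromide
Product: 9 methyl 5-methylhex-5-enoate, via methylenetriphenylphosphorane 8 (not isolated)
Conditions: Ph3PCH3Br (slight excess over base), KN(SiMe3)2, THF, 0 °C; then 6, 0 → 23 °C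
Reagents that add atoms: methyltriphenylphosphonium bromide, C[P+](c1ccccc1)(c1ccccc1)c1ccccc1.[Br-]
Why: Wittig methylenation of the methyl ketone by the non-stabilised ylide is faster than any reaction at the ester and installs the 1,1-disubstituted alkene needed for ring closure.

Step 4
Reactants: 9 methyl 5-methylhex-5-enoate
Product: 10 5-methylhex-5-enal
Conditions: i-Bu2AlH (1.05 equiv), CH2Cl2, −78 °C; then aqueous Rochelle salt
Reagents that add atoms: none
Why: Partial ester reduction stops at the tetrahedral aluminium hemiacetal at low temperature, and this gives the aldehyde on work-up.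

Step 5
Reactants: 5 rac-1-[2-(methoxymethoxy)-4,6-dimethoxyphenyl]prop-2-en-1-ol; 10 5-methylhex-5-enal
Product: 11 (2R,3R)-3-[2-(methoxymethoxy)-4,6-dimethoxyphenyl]-2-(3-methylbut-3-en-1-yl)pent-4-enal
Conditions: [Ir(cod)Cl]2 (3 mol %), (S)-4-(5H-dibenzo[b,f]azepin-5-yl)dinaphtho[2,1-d:1',2'-f][1,3,2]dioxaphosphepine (12 mol %), (S)-2-{bis[3,5-bis(trifluoromethyl)phenyl][(trimethylsilyl)oxy]methyl}pyrrolidine (15 mol %), (MeO)2P(O)OH (cat.), ClCH2CH2Cl, 25 °C
Reagents that add atoms: none
Why: In this dual-catalytic α-allylation of an aldehyde the acid-promoted iridium catalyst ionises either enantiomer of 5 to one π-allyl complex, which the chiral enamine of 10 attacks at the aryl-bearing terminus; the iridium ligand sets the benzylic centre (3R) and the amine sets C2 (2R, erased again in step 7, so its configuration is of no consequence).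

Step 6
Reactants: 11 (2R,3R)-3-[2-(methoxymethoxy)-4,6-dimethoxyphenyl]-2-(3-methylbut-3-en-1-yl)pent-4-enal
Product: 12 (1R,2R)-2-[2-(methoxymethoxy)-4,6-dimethoxyphenyl]-4-methylcyclohex-3-ene-1-carbaldehyde
Conditions: second-generation Grubbs catalyst (H2IMes)(PCy3)Cl2Ru=CHPh (5 mol %), CH2Cl2, 40 °C
Reagents that add atoms: none
Why: Ring-closing metathesis between the vinyl group and the 1,1-disubstituted alkene closes the six-membered ring as a trisubstituted cyclohexene with loss of ethene and leaves both stereocentres untouched.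

Step 7
Reactants: 12 (1R,2R)-2-[2-(methoxymethoxy)-4,6-dimethoxyphenyl]-4-methylcyclohex-3-ene-1-carbaldehyde; 13 iodomethane
Product: 15 (1S,2S)-2-[2-(methoxymethoxy)-4,6-dimethoxyphenyl]-1,4-dimethylcyclohex-3-ene-1-carbaldehyde, via potassium enolate 14 (not isolated)
Conditions: KOt-Bu, THF, 0 °C; then MeI, 0 → 23 °C
Reagents that add atoms: iodomethane, CI
Why: In this enolate C-alkylation of an α-branched aldehyde the exocyclic enolate 14 holds the neighbouring aryl group pseudo-axial to avoid allylic 1,3-strain, so iodomethane should enter from the opposite face and the quaternary centre forms with methyl trans and formyl cis to the aryl group (substrate control by the centre set in step 5).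

Step 8
Reactants: 15 (1S,2S)-2-[2-(methoxymethoxy)-4,6-dimethoxyphenyl]-1,4-dimethylcyclohex-3-ene-1-carbaldehyde; 16 dimethyl (1-diazo-2-oxopropyl)phosphonate
Product: 18 2-[(1R,6S)-6-ethynyl-3,6-dimethylcyclohex-2-en-1-yl]-1,5-dimethoxy-3-(methoxymethoxy)benzene, via dimethyl (diazomethyl)phosphonate 17 (not isolated)
Conditions: K2CO3, MeOH, 0 → 23 °C
Reagents that add atoms: dimethyl (1-diazo-2-oxopropyl)phosphonate, COP(=O)(OC)C(=[N+]=[N-])C(C)=O
Why: The Ohira–Bestmann variant of the Seyferth–Gilbert homologation turns the non-enolisable neopentyl aldehyde into the terminal alkyne under carbonate conditions that cannot epimerise either centre.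

Step 9
Reactants: 19 3,5-dimethoxyphenol; 2 chloromethyl methyl ether
Product: 20 1,3-dimethoxy-5-(methoxymethoxy)benzene
Conditions: MOMCl, i-Pr2NEt, CH2Cl2, 0 → 23 °C
Reagents that add atoms: chloromethyl methyl ether, COCCl
Why: Phenol O-alkylation as in step 1 installs both the protecting group of ring A and the directing group for the next step.

Step 10
Reactants: 20 1,3-dimethoxy-5-(methoxymethoxy)benzene; 21 iodine
Product: 23 2-iodo-1,5-dimethoxy-3-(methoxymethoxy)benzene, via aryllithium 22 (not isolated)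
Conditions: n-BuLi, TMEDA, THF, 0 °C; then I2, −78 → 23 °C
Reagents that add atoms: iodine, II
Why: In this directed ortho-metalation the chelating methoxymethoxy group and the neighbouring methoxy group should steer lithiation to the carbon between them (two equivalent sites), and the iodine quench gives the iodide with the oxygenation pattern of ring A.

Step 11
Reactants: 18 2-[(1R,6S)-6-ethynyl-3,6-dimethylcyclohex-2-en-1-yl]-1,5-dimethoxy-3-(methoxymethoxy)benzene; 23 2-iodo-1,5-dimethoxy-3-(methoxymethoxy)benzene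
Product: 24 2-({(1S,2R)-2-[2-(methoxymethoxy)-4,6-dimethoxyphenyl]-1,4-dimethylcyclohex-3-en-1-yl}ethynyl)-1,5-dimethoxy-3-(methoxymethoxy)benzene
Conditions: Pd(PPh3)4 (5 mol %), CuI (10 mol %), Et3N, DMF, degassed, 60 °C
Reagents that add atoms: none
Why: Sonogashira coupling (oxidative addition of the aryl iodide to zerovalent palladium, transfer of the copper acetylide) joins the two halves, and the linear alkyne keeps the two hindered partners apart in the bond-forming step.

Step 12
Reactants: 24 2-({(1S,2R)-2-[2-(methoxymethoxy)-4,6-dimethoxyphenyl]-1,4-dimethylcyclohex-3-en-1-yl}ethynyl)-1,5-dimethoxy-3-(methoxymethoxy)benzene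
Product: 25 2-[(Z)-2-{(1R,2R)-2-[2-(methoxymethoxy)-4,6-dimethoxyphenyl]-1,4-dimethylcyclohex-3-en-1-yl}ethenyl]-1,5-dimethoxy-3-(methoxymethoxy)benzene
Conditions: H2 (1 atm), Pd/CaCO3 poisoned with Pb(OAc)2 (Lindlar catalyst), quinoline, EtOAc, 23 °C
Reagents that add atoms: none
Why: Lindlar semi-hydrogenation delivers both hydrogens to the same face of the alkyne on the poisoned palladium surface, which gives the Z alkene and leaves the trisubstituted ring alkene alone.

Step 13
Reactants: 25 2-[(Z)-2-{(1R,2R)-2-[2-(methoxymethoxy)-4,6-dimethoxyphenyl]-1,4-dimethylcyclohex-3-en-1-yl}ethenyl]-1,5-dimethoxy-3-(methoxymethoxy)benzene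
Product: 27 2-[(Z)-2-{(1R,2R)-2-(2-hydroxy-4,6-dimethoxyphenyl)-1,4-dimethylcyclohex-3-en-1-yl}ethenyl]-3,5-dimethoxyphenol, via bis(trimethylsilyl) ether 26 (not isolated)
Conditions: Me3SiOTf, 2,2'-bipyridyl, CH3CN, 0 → 23 °C; then H2O
Reagents that add atoms: none
Why: Silyl triflate/bipyridyl cleavage of aryl methoxymethyl ethers runs through a bipyridinium acetal salt and the aryl silyl ether 26 without free Brønsted acid, so the electron-rich Z-styrene should not isomerise and the ring B phenol should not add to the ring alkene.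

Step 14
Reactants: 27 2-[(Z)-2-{(1R,2R)-2-(2-hydroxy-4,6-dimethoxyphenyl)-1,4-dimethylcyclohex-3-en-1-yl}ethenyl]-3,5-dimethoxyphenol; 28 propiolic acid
Product: 29 2-[(Z)-2-{(1R,2R)-1,4-dimethyl-2-[2,4-dimethoxy-6-(prop-2-ynoyloxy)phenyl]cyclohex-3-en-1-yl}ethenyl]-3,5-dimethoxyphenyl prop-2-ynoate
Conditions: HC≡CCO2H (3 equiv), DCC (3 equiv), DMAP (5 mol %), CH2Cl2, −20 → 0 °C
Reagents that add atoms: propiolic acid, C#CC(=O)O
Why: Steglich-type carbodiimide esterification acylates both phenols with the small propiolic acid at low temperature, where conjugate addition to the ynoate is slow.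

Step 15
Reactants: 29 2-[(Z)-2-{(1R,2R)-1,4-dimethyl-2-[2,4-dimethoxy-6-(prop-2-ynoyloxy)phenyl]cyclohex-3-en-1-yl}ethenyl]-3,5-dimethoxyphenyl prop-2-ynoate
Product: 32 8-[(Z)-2-{(1R,2R)-2-(5,7-dimethoxy-2-oxo-2H-chromen-8-yl)-1,4-dimethylcyclohex-3-en-1-yl}ethenyl]-5,7-dimethoxy-2H-chromen-2-one (target CNP0164660.3), via ring-A monocoumarin 30 (not isolated), via ring-B monocoumarin 31 (not isolated)
Conditions: [(2-biphenylyl)(t-Bu)2PAu(NCMe)]SbF6 (10 mol %), 4 Å molecular sieves, ClCH2CH2Cl (0.01 M), 23 → 40 °C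
Reagents that add atoms: none
Why: Monovalent gold π-activates each propiolate alkyne, the free ortho carbon of the arene attacks the terminal alkyne carbon anti to gold to give a Wheland intermediate that rearomatises, and protodeauration of the vinylgold species releases the coumarin and the catalyst. The closest known reaction is the gold- or platinum-catalysed intramolecular hydroarylation of aryl alkynoates to coumarins, here run twice on one substrate. Each pyran-2-one ring (coumarin A on ring A, coumarin B on ring B) closes in the 6-endo-dig mode by forming its C4–C4a bond. No stereocentre is created, and the two existing centres and the Z alkene are spectators. The step needs regioselectivity on each arene, secured because only one carbon ortho to the ester oxygen is unsubstituted and it is activated by an ortho and a para methoxy group, and chemoselectivity for the alkynes over the Z-styryl and ring alkenes, secured by the preference of gold for alkynes and by the short tether to the arene. A preformed, silver-free cationic complex is chosen so that no free strong acid is present to isomerise the electron-rich Z-styrene.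

**Compound list**

1 | 2-hydroxy-4,6-dimethoxybenzaldehyde | COc1cc(O)c(C=O)c(OC)c1 | starting material
2 | chloromethyl methyl ether | COCCl | starting material
3 | 2-(methoxymethoxy)-4,6-dimethoxybenzaldehyde | COCOc1cc(OC)cc(OC)c1C=O | intermediate
4 | vinylmagnesium bromide | C=C[Mg]Br | starting material
5 | rac-1-[2-(methoxymethoxy)-4,6-dimethoxyphenyl]prop-2-en-1-ol | C=CC(O)c1c(OC)cc(OC)cc1OCOC | intermediate
6 | methyl 5-oxohexanoate | COC(=O)CCCC(C)=O | starting material
7 | methyltriphenylphosphonium bromide | C[P+](c1ccccc1)(c1ccccc1)c1ccccc1.[Br-] | starting material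
8 | methylenetriphenylphosphorane (formed in the flask) | C=P(c1ccccc1)(c1ccccc1)c1ccccc1 | intermediate
9 | methyl 5-methylhex-5-enoate | COC(=O)CCCC(C)=C | intermediate
10 | 5-methylhex-5-enal | O=CCCCC(C)=C | intermediate
11 | (2R,3R)-3-[2-(methoxymethoxy)-4,6-dimethoxyphenyl]-2-(3-methylbut-3-en-1-yl)pent-4-enal | O=C[C@H](CCC(C)=C)[C@@H](C=C)c1c(OC)cc(OC)cc1OCOC | intermediate
12 | (1R,2R)-2-[2-(methoxymethoxy)-4,6-dimethoxyphenyl]-4-methylcyclohex-3-ene-1-carbaldehyde (formyl trans to aryl) | O=C[C@@H]1CCC(C)=C[C@H]1c1c(OC)cc(OC)cc1OCOC | intermediate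
13 | iodomethane | CI | starting material
14 | potassium [(2R)-2-[2-(methoxymethoxy)-4,6-dimethoxyphenyl]-4-methylcyclohex-3-en-1-ylidene]methanolate (enolate of 12, C1 planar, formed in the flask) | [K+].[O-]C=C1CCC(C)=C[C@H]1c1c(OC)cc(OC)cc1OCOC | intermediate
15 | (1S,2S)-2-[2-(methoxymethoxy)-4,6-dimethoxyphenyl]-1,4-dimethylcyclohex-3-ene-1-carbaldehyde (formyl cis to aryl, methyl trans) | O=C[C@@]1(C)CCC(C)=C[C@H]1c1c(OC)cc(OC)cc1OCOC | intermediate
16 | dimethyl (1-diazo-2-oxopropyl)phosphonate | COP(=O)(OC)C(=[N+]=[N-])C(C)=O | starting material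
17 | dimethyl (diazomethyl)phosphonate (formed in the flask) | COP(=O)(OC)C=[N+]=[N-] | intermediate
18 | 2-[(1R,6S)-6-ethynyl-3,6-dimethylcyclohex-2-en-1-yl]-1,5-dimethoxy-3-(methoxymethoxy)benzene | C#C[C@@]1(C)CCC(C)=C[C@H]1c1c(OC)cc(OC)cc1OCOC | intermediate
19 | 3,5-dimethoxyphenol | COc1cc(O)cc(OC)c1 | starting material
20 | 1,3-dimethoxy-5-(methoxymethoxy)benzene | COCOc1cc(OC)cc(OC)c1 | intermediate
21 | iodine | II | starting material
22 | [2,4-dimethoxy-6-(methoxymethoxy)phenyl]lithium (formed in the flask) | [Li]c1c(OC)cc(OC)cc1OCOC | intermediate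
23 | 2-iodo-1,5-dimethoxy-3-(methoxymethoxy)benzene | COCOc1cc(OC)cc(OC)c1I | intermediate
24 | 2-({(1S,2R)-2-[2-(methoxymethoxy)-4,6-dimethoxyphenyl]-1,4-dimethylcyclohex-3-en-1-yl}ethynyl)-1,5-dimethoxy-3-(methoxymethoxy)benzene | COCOc1cc(OC)cc(OC)c1C#C[C@@]1(C)CCC(C)=C[C@H]1c1c(OC)cc(OC)cc1OCOC | intermediate
25 | 2-[(Z)-2-{(1R,2R)-2-[2-(methoxymethoxy)-4,6-dimethoxyphenyl]-1,4-dimethylcyclohex-3-en-1-yl}ethenyl]-1,5-dimethoxy-3-(methoxymethoxy)benzene | COCOc1cc(OC)cc(OC)c1/C=C\[C@@]1(C)CCC(C)=C[C@H]1c1c(OC)cc(OC)cc1OCOC | intermediate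
26 | bis(trimethylsilyl) ether of 27 (formed in the flask) | C[Si](C)(C)Oc1cc(OC)cc(OC)c1/C=C\[C@@]1(C)CCC(C)=C[C@H]1c1c(OC)cc(OC)cc1O[Si](C)(C)C | intermediate
27 | 2-[(Z)-2-{(1R,2R)-2-(2-hydroxy-4,6-dimethoxyphenyl)-1,4-dimethylcyclohex-3-en-1-yl}ethenyl]-3,5-dimethoxyphenol | Oc1cc(OC)cc(OC)c1/C=C\[C@@]1(C)CCC(C)=C[C@H]1c1c(OC)cc(OC)cc1O | intermediate
28 | propiolic acid | C#CC(=O)O | starting material
29 | 2-[(Z)-2-{(1R,2R)-1,4-dimethyl-2-[2,4-dimethoxy-6-(prop-2-ynoyloxy)phenyl]cyclohex-3-en-1-yl}ethenyl]-3,5-dimethoxyphenyl prop-2-ynoate (precursor of the key step) | C#CC(=O)Oc1cc(OC)cc(OC)c1/C=C\[C@@]1(C)CCC(C)=C[C@H]1c1c(OC)cc(OC)cc1OC(=O)C#C | intermediate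
30 | monocyclised compound with coumarin A closed and the ring B propiolate intact (formed in the flask) | COc1cc(OC)c2ccc(=O)oc2c1/C=C\[C@@]1(C)CCC(C)=C[C@H]1c1c(OC)cc(OC)cc1OC(=O)C#C | intermediate
31 | monocyclised compound with coumarin B closed and the ring A propiolate intact (formed in the flask) | C#CC(=O)Oc1cc(OC)cc(OC)c1/C=C\[C@@]1(C)CCC(C)=C[C@H]1c1c(OC)cc(OC)c2ccc(=O)oc12 | intermediate
32 | 8-[(Z)-2-{(1R,2R)-2-(5,7-dimethoxy-2-oxo-2H-chromen-8-yl)-1,4-dimethylcyclohex-3-en-1-yl}ethenyl]-5,7-dimethoxy-2H-chromen-2-one (CNP0164660.3) | COc1cc(OC)c2ccc(=O)oc2c1/C=C\[C@@]1(C)CCC(C)=C[C@H]1c1c(OC)cc(OC)c2ccc(=O)oc12 | target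

**Step count.** Total: 15 steps. Longest linear sequence: 11 steps (1, 2, 5, 6, 7, 8, 11, 12, 13, 14, 15).

**The three steps most likely to fail**

Step 15 (double hydroarylation). What may go wrong: Z-to-E isomerisation of the electron-rich styryl alkene by gold or by traces of acid, or a competing enyne cyclisation onto the styryl or ring alkene before the second lactone has closed. Fallback: the route is left at bis-phenol 27, and each lactone is built by formylation and intramolecular Wittig ring closure. Magnesium-mediated ortho-formylation (MgCl2, Et3N, paraformaldehyde, THF, reflux) should place a formyl group on the single free ortho carbon of each phenol and give 3-[(Z)-2-{(1R,2R)-2-(3-formyl-2-hydroxy-4,6-dimethoxyphenyl)-1,4-dimethylcyclohex-3-en-1-yl}ethenyl]-2-hydroxy-4,6-dimethoxybenzaldehyde F1. Heating F1 with (triphenylphosphoranylidene)ketene, Ph3P=C=C=O, in toluene at 90 °C should acylate both phenols to the bis(phosphoranylideneacetate) F2, which is not isolated. Each ester ylide of F2 then condenses with the neighbouring aldehyde and forms the C3–C4 double bond, which returns the route at target 32.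

Step 5 (iridium/amine allylation). What may go wrong: ionisation of the very electron-rich carbinol 5 by the acid promoter without iridium, which would lower the enantiomeric purity or send the nucleophile to the linear terminus. Fallback: an acid-free allylic alkylation of a linear carbonate with a stabilised nucleophile, setting out from aldehyde 3 and rejoining at 12.
- Horner–Wadsworth–Emmons reaction of 3 with trimethyl phosphonoacetate (NaH, THF) should give methyl (E)-3-[2-(methoxymethoxy)-4,6-dimethoxyphenyl]prop-2-enoate F3.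
- Reduction with i-Bu2AlH gives (E)-3-[2-(methoxymethoxy)-4,6-dimethoxyphenyl]prop-2-en-1-ol F4, and methyl chloroformate with pyridine gives the methyl carbonate F5.
- Iridium-catalysed allylic alkylation of F5 with dimethyl malonate ([Ir(cod)Cl]2, the binaphthol-derived phosphoramidite of bis[1-(2-methoxyphenyl)ethyl]amine in the enantiomer that leads to the R centre, THF) should give the branched malonate, dimethyl 2-{(1R)-1-[2-(methoxymethoxy)-4,6-dimethoxyphenyl]prop-2-en-1-yl}propanedioate F6.
- Alkylation (NaH, 4-iodo-2-methylbut-1-ene, DMF) gives the diene, dimethyl 2-{(1S)-1-[2-(methoxymethoxy)-4,6-dimethoxyphenyl]prop-2-en-1-yl}-2-(3-methylbut-3-en-1-yl)propanedioate F7.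
- Ring-closing metathesis as in step 6 gives dimethyl (2S)-2-[2-(methoxymethoxy)-4,6-dimethoxyphenyl]-4-methylcyclohex-3-ene-1,1-dicarboxylate F8.
- Krapcho demethoxycarbonylation (LiCl, wet DMSO, 150 °C) followed by NaOMe equilibration gives methyl (1R,2R)-2-[2-(methoxymethoxy)-4,6-dimethoxyphenyl]-4-methylcyclohex-3-ene-1-carboxylate F9.
- Reduction with i-Bu2AlH at −78 °C gives aldehyde 12, where the route is rejoined before step 7. Any C1 epimer is harmless because step 7 planarises C1.

Step 12 (semi-hydrogenation). What may go wrong: slow hydrogen uptake at an alkyne shielded by the quaternary carbon and by two ortho substituents, so that conversion stays incomplete or forcing leads to over-reduction. Fallback: the Z alkene is made by olefination and cross-coupling without an alkyne, setting out from aldehyde 15 and rejoining at 25 (steps 8, 11 and 12 are replaced). Stork–Zhao olefination of 15 with the ylide from (iodomethyl)triphenylphosphonium iodide and NaN(SiMe3)2 (THF/DMPU, −78 °C) should give 2-{(1R,6S)-6-[(Z)-2-iodoethenyl]-3,6-dimethylcyclohex-2-en-1-yl}-1,5-dimethoxy-3-(methoxymethoxy)benzene F10. Aryllithium 22, generated from 20 as in step 10, is transmetalated with ZnCl2 to [2,4-dimethoxy-6-(methoxymethoxy)phenyl]zinc chloride F11. Negishi coupling of F10 with F11 (Pd2(dba)3, 2-dicyclohexylphosphino-2',6'-dimethoxybiphenyl, THF, 50 °C) proceeds with retention of the alkene geometry and gives 25, which continues with step 13.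

Further compounds
F1 | step 15 | 3-[(Z)-2-{(1R,2R)-2-(3-formyl-2-hydroxy-4,6-dimethoxyphenyl)-1,4-dimethylcyclohex-3-en-1-yl}ethenyl]-2-hydroxy-4,6-dimethoxybenzaldehyde | O=Cc1c(OC)cc(OC)c(/C=C\[C@@]2(C)CCC(C)=C[C@H]2c2c(OC)cc(OC)c(C=O)c2O)c1O
F2 | step 15 | bis[(triphenylphosphoranylidene)acetate] of F1 (not isolated) | O=Cc1c(OC)cc(OC)c(/C=C\[C@@]2(C)CCC(C)=C[C@H]2c2c(OC)cc(OC)c(C=O)c2OC(=O)C=P(c2ccccc2)(c2ccccc2)c2ccccc2)c1OC(=O)C=P(c1ccccc1)(c1ccccc1)c1ccccc1
F3 | step 5 | methyl (E)-3-[2-(methoxymethoxy)-4,6-dimethoxyphenyl]prop-2-enoate | COC(=O)/C=C/c1c(OC)cc(OC)cc1OCOC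
F4 | step 5 | (E)-3-[2-(methoxymethoxy)-4,6-dimethoxyphenyl]prop-2-en-1-ol | OC/C=C/c1c(OC)cc(OC)cc1OCOC
F5 | step 5 | (E)-3-[2-(methoxymethoxy)-4,6-dimethoxyphenyl]prop-2-en-1-yl methyl carbonate | COC(=O)OC/C=C/c1c(OC)cc(OC)cc1OCOC
F6 | step 5 | dimethyl 2-{(1R)-1-[2-(methoxymethoxy)-4,6-dimethoxyphenyl]prop-2-en-1-yl}propanedioate | COC(=O)C(C(=O)OC)[C@@H](C=C)c1c(OC)cc(OC)cc1OCOC
F7 | step 5 | dimethyl 2-{(1S)-1-[2-(methoxymethoxy)-4,6-dimethoxyphenyl]prop-2-en-1-yl}-2-(3-methylbut-3-en-1-yl)propanedioate | COC(=O)C(CCC(C)=C)(C(=O)OC)[C@@H](C=C)c1c(OC)cc(OC)cc1OCOC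
F8 | step 5 | dimethyl (2S)-2-[2-(methoxymethoxy)-4,6-dimethoxyphenyl]-4-methylcyclohex-3-ene-1,1-dicarboxylate | COC(=O)C1(C(=O)OC)CCC(C)=C[C@H]1c1c(OC)cc(OC)cc1OCOC
F9 | step 5 | methyl (1R,2R)-2-[2-(methoxymethoxy)-4,6-dimethoxyphenyl]-4-methylcyclohex-3-ene-1-carboxylate | COC(=O)[C@@H]1CCC(C)=C[C@H]1c1c(OC)cc(OC)cc1OCOC
F10 | step 12 | 2-{(1R,6S)-6-[(Z)-2-iodoethenyl]-3,6-dimethylcyclohex-2-en-1-yl}-1,5-dimethoxy-3-(methoxymethoxy)benzene | I/C=C\[C@@]1(C)CCC(C)=C[C@H]1c1c(OC)cc(OC)cc1OCOC
F11 | step 12 | [2,4-dimethoxy-6-(methoxymethoxy)phenyl]zinc chloride | Cl[Zn]c1c(OC)cc(OC)cc1OCOC
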